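**Strategy.** Ring B (C5–C6–C8–C9–C10) with its C7 carboxyl on C6 is treated as a cyclohexene in disguise, exploiting the 1,6-relationship between C7 and C8. In a tricycle made from dehydroandrographolide, ozonolysis of the C7=C8 bond of the six-membered ring (C5–C6–C7–C8–C9–C10) and amine-mediated aldol condensation in the same flask bond C6 to C8 and push C7 out as the formyl carbon, while the 13-ketone steers dehydration to a C8=C14 enone. The precursor is a β,γ-unsaturated tricyclic ketone assembled by side-chain cleavage, Felkin aldol and a carbonyl-ene closure of ring C; the enone product then takes up allene, and a ketyl ring expansion completes ring D.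

Key step: step 11

Remark: gibberellane numbering is used throughout (C14 = former exocyclic methylene carbon of the labdane; C12 and C13 come from the ketene acetal; C15–C17 from allene). The 11R configuration from Felkin control and the 6β configuration from equilibration are assumptions argued in the Why lines. TMSE = 2-(trimethylsilyl)ethyl, TBS = tert-butyldimethylsilyl.

Step 1
Reactants: 1 dehydroandrographolide (14-deoxy-11,12-didehydroandrographolide)
Product: 3 19-carboxylic acid of 1 (3-OH and dienyl lactone unchanged), via 19-aldehyde 2 (not isolated)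
Conditions: TEMPO (cat.), PhI(OAc)2, MeCN/H2O (1:1), rt
Reagents that add atoms: water, O
Why: Oxoammonium oxidation (TEMPO/PhI(OAc)2) should select the primary C19 alcohol over the hindered secondary C3 alcohol and, in aqueous acetonitrile, carry the aldehyde hydrate on to the acid; no stereocentre is touched.

Step 2
Reactants: 3 19-carboxylic acid
Product: 4 TMSE ester of 3
Conditions: Cl3CC(=NH)OCH2CH2SiMe3, PhMe, 100 °C
Reagents that add atoms: 2-(trimethylsilyl)ethyl 2,2,2-trichloroacetimidate, C[Si](C)(C)CCOC(=N)C(Cl)(Cl)Cl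
Why: Promoter-free trichloroacetimidate esterification alkylates only the carboxylic acid (which protonates the imidate), so the hindered axial acid is esterified without activating the carboxyl next to the free C3 hydroxyl.

Step 3
Reactants: 4 TMSE ester
Product: 5 3-oxo TMSE ester (β-keto ester)
Conditions: Dess–Martin periodinane, NaHCO3, CH2Cl2, rt
Reagents that add atoms: none
Why: Dess–Martin oxidation of the secondary alcohol removes the equatorial C3 stereocentre that must be inverted; C4 is quaternary, so nothing can epimerise.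

Step 4
Reactants: 5 3-oxo TMSE ester
Product: 6 C11 aldehyde (decalin with C9–CHO, exocyclic C8=C14H2, 3-ketone, C19 TMSE ester)
Conditions: KMnO4, MgSO4, THF/H2O, 0 °C
Reagents that add atoms: potassium permanganate, [K+].[O-][Mn](=O)(=O)=O
Why: Permanganate oxidative cleavage (Lemieux–von Rudloff type) should attack the accessible 1,2-disubstituted C11=C12 bond of the dienyl lactone faster than the hindered 1,1-disubstituted exocyclic alkene, excising the butenolide; the buffered cold medium should spare the aldehyde and the C9 stereocentre.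

Step 5
Reactants: 6 C11 aldehyde; 7 tert-butyl[(1-methoxyethenyl)oxy]dimethylsilane
Product: 8 aldol adduct (methyl ester at C13, 11R-hydroxyl, 3-ketone)
Conditions: BF3·OEt2, CH2Cl2, −78 °C; aq. NaHCO3
Reagents that add atoms: none
Why: Mukaiyama aldol addition is chemoselective for the aldehyde over the hindered C3 ketone and should follow the Felkin–Anh model (attack anti to the quaternary C10 substituent on C9), setting the 11R carbinol of the target without base that would conjugate the β,γ-unsaturated aldehyde.

Step 6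
Reactants: 8 aldol adduct
Product: 9 3,11-diol (3-OH axial and trans to the C19 ester)
Conditions: KBH(s-Bu)3 (K-Selectride), THF, −78 °C; H2O
Reagents that add atoms: none
Why: The bulky trialkylborohydride should attack the 4,4-disubstituted cyclohexanone along the equatorial trajectory (kinetic, sterically controlled ketone reduction), giving the axial 3-alcohol; both esters are inert at −78 °C.

Step 7
Reactants: 9 3,11-diol
Product: 10 3,11-bis(TBS) ether methyl ester
Conditions: TBSOTf, 2,6-lutidine, CH2Cl2, 0 °C to rt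
Reagents that add atoms: tert-butyldimethylsilyl triflate, CC(C)(C)[Si](C)(C)OS(=O)(=O)C(F)(F)F
Why: Silyl triflate silylation protects both hindered secondary alcohols in one operation; the ketone is already reduced, so no enol silylation competes.

Step 8
Reactants: 10 bis(TBS) ether methyl ester
Product: 11 C13 aldehyde (β-silyloxy aldehyde)
Conditions: i-Bu2AlH, CH2Cl2, −78 °C; aq. KNaC4H4O6
Reagents that add atoms: none
Why: Partial ester reduction stops at the aluminium hemiacetal at −78 °C, and the neopentyl axial C19 ester is too hindered to react.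

Step 9
Reactants: 11 C13 aldehyde
Product: 12 tricyclic 13-alcohol (ring C closed through C13–C14, C7=C8 alkene)
Conditions: Me2AlCl, CH2Cl2, −78 to −20 °C; aq. HCl
Reagents that add atoms: none
Why: Lewis-acid-promoted type 2 carbonyl-ene reaction: the exocyclic methylene carbon C14 attacks the activated aldehyde to close six-membered ring C while the allylic C7 hydrogen is transferred, placing the alkene at C7=C8; the C13 carbinol configuration (drawn trans to the C11 silyloxy group) is inconsequential because C13 is oxidised next.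

Step 10
Reactants: 12 tricyclic 13-alcohol
Product: 13 tricyclic 13-ketone with C7=C8 alkene (β,γ-unsaturated ketone)
Conditions: Dess–Martin periodinane, NaHCO3, CH2Cl2, 0 °C
Reagents that add atoms: none
Why: Buffered Dess–Martin oxidation should give the ketone without moving the C7=C8 bond into conjugation.

Step 11
Reactants: 13 tricyclic 13-ketone
Product: 15 ring-contracted enone aldehyde (cyclopentane ring B C5–C6–C8–C9–C10 with 6β-CHO; ring C 8(14)-en-13-one), via seco aldehyde-dione 14 (not isolated)
Conditions: O3, CH2Cl2/MeOH, −78 °C; Me2S, −78 °C to rt; then pyrrolidine, AcOH, PhMe, 40 °C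
Reagents that add atoms: ozone, [O-][O+]=O
Why: Ozone cleaves the only C=C bond (C7=C8) to the C7 aldehyde and a C8/C13 1,3-dione; the amine turns the aldehyde into its enamine, whose C6 attacks C8 of the enolised dione, and loss of water by vinylogous addition–elimination gives the C8=C14 enone, so the cyclohexene ring B becomes a cyclopentane with C7 extruded as the formyl group. The closest known reaction type is the ozonolysis/intramolecular aldol condensation ring contraction of cyclohexenes, ended here like a Robinson-type cyclodehydration onto a 1,3-dione. Ring B closes by a 5-(enolexo)-exo-trig aldol addition forming the C6–C8 bond. The new C6 stereocentre is epimerisable and should settle with the formyl group on the β face, trans to quaternary C4 and away from the α-oriented C19 ester and C20 methyl, while C5, C9 and C10 are carried over unchanged. The step needs attack at C8 (five-membered ring) and not C13 (seven-membered ring), and dehydration towards C14 and not C6: ring size secures the first, conjugation with the 13-ketone in a six-membered ring (instead of a cyclopentene inside the trans-fused A/B hydrindane) the second, and C9 is spared because the dione enolises at C14.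

Step 12
Reactants: 15 enone aldehyde
Product: 16 C7 carboxylic acid
Conditions: NaClO2, NaH2PO4, 2-methyl-2-butene, t-BuOH/H2O, rt
Reagents that add atoms: sodium chlorite, [Na+].[O-]Cl=O
Why: Pinnick oxidation converts the aldehyde to the acid with hypochlorite scavenged by the alkene additive; enone, silyl ethers and the C6 configuration are unaffected at buffered pH.

Step 13
Reactants: 16 C7 carboxylic acid
Product: 17 7,19-bis(TMSE) ester enone
Conditions: Cl3CC(=NH)OCH2CH2SiMe3, PhMe, 100 °C
Reagents that add atoms: 2-(trimethylsilyl)ethyl 2,2,2-trichloroacetimidate, C[Si](C)(C)CCOC(=N)C(Cl)(Cl)Cl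
Why: The same promoter-free imidate esterification as in step 2 masks the acid as a second fluoride-labile ester for the ketyl and xanthate chemistry.

Step 14
Reactants: 17 bis(TMSE) ester enone; 18 allene
Product: 19 allene photoadduct (methylenecyclobutane C8–C15–C16(=C17H2)–C14 cis-fused to ring C, 13-ketone)
Conditions: hν (350 nm, uranium-glass filter), allene (excess), THF, −78 °C
Reagents that add atoms: none
Why: Enone–allene [2+2] photocycloaddition (head-to-head: allene CH2 to the β-carbon C8, central carbon to C14) forges quaternary C8; the excited β-carbon should pyramidalise within a cis-fused B/C hydrindane and react on the face anti to the C20 methyl, so C15 enters cis to H9 as in the target, and the cis cyclobutane fusion fixes C14.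

Step 15
Reactants: 19 allene photoadduct
Product: 20 13-hydroxy gibberell-16-ene 7,19-bis(TMSE) ester 3,11-bis(TBS) ether
Conditions: SmI2, HMPA, t-BuOH, THF, −78 to 0 °C
Reagents that add atoms: none
Why: Ketyl–olefin rearrangement: the divalent-samarium ketyl at C13 adds 3-exo to C16 and the cyclopropylcarbinyl radical reopens by cleaving the strained C14–C16 bond (one-carbon ring expansion of the cyclobutane to ring D); the C14 radical is reduced and protonated, and the C13 configuration is dictated by the bridged geometry.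

Step 16
Reactants: 20 13-hydroxy gibberellene
Product: 21 13-O-(S-methyl dithiocarbonate) of 20
Conditions: KH, CS2, THF, 0 °C; then MeI
Reagents that add atoms: carbon disulfide, S=C=S; iodomethane, CI
Why: Xanthate formation (Barton–McCombie activation) on the tertiary bridgehead alkoxide; Chugaev elimination is impossible at the bridgehead, so the xanthate should be stable.

Step 17
Reactants: 21 xanthate
Product: 22 3,11-bis(TBS) ether 7,19-bis(TMSE) ester of the target
Conditions: Bu3SnH, AIBN, PhMe, 100 °C
Reagents that add atoms: none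
Why: Barton–McCombie deoxygenation: the bridgehead C13 radical cannot delocalise into the orthogonal C16=C17 bond and should simply abstract hydrogen from the stannane, the bicycle enforcing the configuration.

Step 18
Reactants: 22 protected target
Product: 23 target diol diacid CNP0232910.1
Conditions: Bu4NF, THF, 50 °C; aq. HCl to pH 3
Reagents that add atoms: none
Why: Fluoride cleaves both silyl ethers and both TMSE esters (β-elimination to ethylene and fluorotrimethylsilane) in one operation, avoiding acid that would isomerise the exocyclic alkene and strong base that would invite retro-aldol at C3.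

**Compound list**

1 | dehydroandrographolide (14-deoxy-11,12-didehydroandrographolide; equatorial 3-OH, axial 19-CH2OH) | O=C1OCC=C1/C=C/[C@H]1[C@]2(C)CC[C@@H](O)[C@@](C)(CO)[C@H]2CCC1=C | starting material
2 | 19-aldehyde of 1 | O=C1OCC=C1/C=C/[C@H]1[C@]2(C)CC[C@@H](O)[C@@](C)(C=O)[C@H]2CCC1=C | intermediate
3 | 19-carboxylic acid of 1 | O=C1OCC=C1/C=C/[C@H]1[C@]2(C)CC[C@@H](O)[C@@](C)(C(=O)O)[C@H]2CCC1=C | intermediate
4 | TMSE ester of 3 | O=C1OCC=C1/C=C/[C@H]1[C@]2(C)CC[C@@H](O)[C@@](C)(C(=O)OCC[Si](C)(C)C)[C@H]2CCC1=C | intermediate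
5 | 3-oxo TMSE ester | O=C1OCC=C1/C=C/[C@H]1[C@]2(C)CCC(=O)[C@@](C)(C(=O)OCC[Si](C)(C)C)[C@H]2CCC1=C | intermediate
6 | C11 aldehyde (C9–CHO, exocyclic C8=C14H2, 3-ketone, C19 TMSE ester) | O=C[C@H]1[C@]2(C)CCC(=O)[C@@](C)(C(=O)OCC[Si](C)(C)C)[C@H]2CCC1=C | intermediate
7 | tert-butyl[(1-methoxyethenyl)oxy]dimethylsilane | C=C(OC)O[Si](C)(C)C(C)(C)C | starting material
8 | aldol adduct (11R-hydroxy methyl ester, 3-ketone) | COC(=O)C[C@@H](O)[C@H]1[C@]2(C)CCC(=O)[C@@](C)(C(=O)OCC[Si](C)(C)C)[C@H]2CCC1=C | intermediate
9 | 3,11-diol (3-OH axial) | COC(=O)C[C@@H](O)[C@H]1[C@]2(C)CC[C@H](O)[C@@](C)(C(=O)OCC[Si](C)(C)C)[C@H]2CCC1=C | intermediate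
10 | 3,11-bis(TBS) ether methyl ester | COC(=O)C[C@@H](O[Si](C)(C)C(C)(C)C)[C@H]1[C@]2(C)CC[C@H](O[Si](C)(C)C(C)(C)C)[C@@](C)(C(=O)OCC[Si](C)(C)C)[C@H]2CCC1=C | intermediate
11 | C13 aldehyde (3,11-bis-TBS) | O=CC[C@@H](O[Si](C)(C)C(C)(C)C)[C@H]1[C@]2(C)CC[C@H](O[Si](C)(C)C(C)(C)C)[C@@](C)(C(=O)OCC[Si](C)(C)C)[C@H]2CCC1=C | intermediate
12 | tricyclic 13-alcohol, C7=C8 alkene | O[C@@H]1C[C@@H](O[Si](C)(C)C(C)(C)C)[C@H]2[C@]3(C)CC[C@H](O[Si](C)(C)C(C)(C)C)[C@@](C)(C(=O)OCC[Si](C)(C)C)[C@H]3CC=C2C1 | intermediate
13 | tricyclic 13-ketone, C7=C8 alkene | O=C1C[C@@H](O[Si](C)(C)C(C)(C)C)[C@H]2[C@]3(C)CC[C@H](O[Si](C)(C)C(C)(C)C)[C@@](C)(C(=O)OCC[Si](C)(C)C)[C@H]3CC=C2C1 | intermediate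
14 | 7,8-seco 7-al-8,13-dione | O=C1C[C@@H](O[Si](C)(C)C(C)(C)C)[C@@H]([C@]2(C)CC[C@H](O[Si](C)(C)C(C)(C)C)[C@@](C)(C(=O)OCC[Si](C)(C)C)[C@H]2CC=O)C(=O)C1 | intermediate
15 | ring-contracted enone aldehyde (6β-CHO, 8(14)-en-13-one) | O=C[C@@H]1C2=CC(=O)C[C@@H](O[Si](C)(C)C(C)(C)C)[C@H]2[C@]3(C)CC[C@H](O[Si](C)(C)C(C)(C)C)[C@@](C)(C(=O)OCC[Si](C)(C)C)[C@H]31 | intermediate
16 | C7 carboxylic acid | OC(=O)[C@@H]1C2=CC(=O)C[C@@H](O[Si](C)(C)C(C)(C)C)[C@H]2[C@]3(C)CC[C@H](O[Si](C)(C)C(C)(C)C)[C@@](C)(C(=O)OCC[Si](C)(C)C)[C@H]31 | intermediate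
17 | 7,19-bis(TMSE) ester enone | C[Si](C)(C)CCOC(=O)[C@@H]1C2=CC(=O)C[C@@H](O[Si](C)(C)C(C)(C)C)[C@H]2[C@]3(C)CC[C@H](O[Si](C)(C)C(C)(C)C)[C@@](C)(C(=O)OCC[Si](C)(C)C)[C@H]31 | intermediate
18 | allene (propadiene) | C=C=C | starting material
19 | allene photoadduct (methylenecyclobutane on C8–C14, 13-ketone) | C=C1C[C@]23[C@H]1C(=O)C[C@@H](O[Si](C)(C)C(C)(C)C)[C@H]2[C@]4(C)CC[C@H](O[Si](C)(C)C(C)(C)C)[C@@](C)(C(=O)OCC[Si](C)(C)C)[C@H]4[C@@H]3C(=O)OCC[Si](C)(C)C | intermediate
20 | 13-hydroxy gibberell-16-ene bis(TMSE) ester bis(TBS) ether | C=C1C[C@]23C[C@@]1(O)C[C@@H](O[Si](C)(C)C(C)(C)C)[C@H]2[C@]1(C)CC[C@H](O[Si](C)(C)C(C)(C)C)[C@@](C)(C(=O)OCC[Si](C)(C)C)[C@H]1[C@@H]3C(=O)OCC[Si](C)(C)C | intermediate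
21 | 13-O-(S-methyl dithiocarbonate) of 20 | C=C1C[C@]23C[C@@]1(OC(=S)SC)C[C@@H](O[Si](C)(C)C(C)(C)C)[C@H]2[C@]1(C)CC[C@H](O[Si](C)(C)C(C)(C)C)[C@@](C)(C(=O)OCC[Si](C)(C)C)[C@H]1[C@@H]3C(=O)OCC[Si](C)(C)C | intermediate
22 | 3,11-bis(TBS) ether 7,19-bis(TMSE) ester of the target | C=C1C[C@]23C[C@H]1C[C@@H](O[Si](C)(C)C(C)(C)C)[C@H]2[C@]1(C)CC[C@H](O[Si](C)(C)C(C)(C)C)[C@@](C)(C(=O)OCC[Si](C)(C)C)[C@H]1[C@@H]3C(=O)OCC[Si](C)(C)C | intermediate
23 | CNP0232910.1 (3-OH axial and trans to the C19 acid, 11R-OH, 6β-COOH, 16-ene) | C=C1C[C@]23C[C@H]1C[C@@H](O)[C@H]2[C@]1(C)CC[C@H](O)[C@@](C)(C(=O)O)[C@H]1[C@@H]3C(=O)O | target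

**Totals.** Total step count: 18. Longest linear sequence: 18 steps (from 1; 7 and 18 are commercial).

**Steps most likely to fail**

Step 11 (key step). During the amine-mediated condensation the dione-aldehyde may epimerise at C9, lose the C11 silyloxy group by β-elimination from the 13-ketone, or close in a wrong aldol mode. The fallback sets out from 12 and comes back at 15; it contracts the ring before C13 is oxidised, so that neither a 1,3-dione nor a β-silyloxy ketone meets the amine. Ozonolysis of 12 (O3, CH2Cl2/MeOH, −78 °C; PPh3) would give the hydroxy seco keto-aldehyde F1. L-Proline in DMSO at rt would effect the aldol addition alone, giving the ring-contracted ketol F2 (tertiary 8-OH, drawn β; its configuration is inconsequential). Dess–Martin periodinane would then oxidise the C13 carbinol to the β-hydroxy ketone F3, which DBU should dehydrate (E1cB towards C14) to 15.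

Step 15. The ketyl may fragment the cyclobutane directly (C8–C14 scission to an enolate), dimerise or be over-reduced instead of migrating the vinyl carbon. The fallback sets out from 19 and comes back at 22, bypassing 20 and 21, with a neutral alkyl radical in place of the ketyl. NaBH4 in MeOH at 0 °C should reduce the 13-ketone from the face opposite the cyclobutane to the secondary alcohol F4. PhOC(S)Cl, pyridine and DMAP would give the thionocarbonate F5. Bu3SnH/AIBN in PhMe at 100 °C would then generate the C13 radical, whose 1,2-vinyl shift (3-exo closure on C16, reopening of the C14–C16 bond; a Dowd–Beckwith-type ring expansion) and hydrogen abstraction at C14 give 22.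

Step 14. The photocycloaddition may show poor facial or head-to-head selectivity, or the β,γ-unsaturated ketone product may undergo secondary photoreactions (1,3-acyl shift). The fallback sets out from 17 and comes back at 20, replacing photochemistry by a polar/ketyl sequence. Conjugate propargylation of the enone with allenyltributylstannane and TiCl4 in CH2Cl2 at −78 °C (same facial bias at C8) would give the propargyl ketone F6. SmI2/HMPA/t-BuOH would then close ring D by ketyl–alkyne 5-exo-dig cyclisation, the vinyl radical abstracting hydrogen to give 20.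

**Further compounds**

F1 | step 11 | hydroxy seco keto-aldehyde (from ozonolysis of 12) | O[C@@H]1C[C@@H](O[Si](C)(C)C(C)(C)C)[C@@H]([C@]2(C)CC[C@H](O[Si](C)(C)C(C)(C)C)[C@@](C)(C(=O)OCC[Si](C)(C)C)[C@H]2CC=O)C(=O)C1
F2 | step 11 | ring-contracted ketol (8,13-diol, 6β-CHO) | O[C@]12C[C@H](O)C[C@@H](O[Si](C)(C)C(C)(C)C)[C@H]1[C@]3(C)CC[C@H](O[Si](C)(C)C(C)(C)C)[C@@](C)(C(=O)OCC[Si](C)(C)C)[C@H]3[C@@H]2C=O
F3 | step 11 | 8-hydroxy-13-ketone aldehyde | O[C@]12CC(=O)C[C@@H](O[Si](C)(C)C(C)(C)C)[C@H]1[C@]3(C)CC[C@H](O[Si](C)(C)C(C)(C)C)[C@@](C)(C(=O)OCC[Si](C)(C)C)[C@H]3[C@@H]2C=O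
F4 | step 15 | 13-alcohol of photoadduct 19 | C=C1C[C@]23[C@H]1[C@H](O)C[C@@H](O[Si](C)(C)C(C)(C)C)[C@H]2[C@]4(C)CC[C@H](O[Si](C)(C)C(C)(C)C)[C@@](C)(C(=O)OCC[Si](C)(C)C)[C@H]4[C@@H]3C(=O)OCC[Si](C)(C)C
F5 | step 15 | 13-O-phenyl thionocarbonate of F4 | C=C1C[C@]23[C@H]1[C@H](OC(=S)Oc5ccccc5)C[C@@H](O[Si](C)(C)C(C)(C)C)[C@H]2[C@]4(C)CC[C@H](O[Si](C)(C)C(C)(C)C)[C@@](C)(C(=O)OCC[Si](C)(C)C)[C@H]4[C@@H]3C(=O)OCC[Si](C)(C)C
F6 | step 14 | 8-propargyl 13-ketone | C#CC[C@]12CC(=O)C[C@@H](O[Si](C)(C)C(C)(C)C)[C@H]1[C@]3(C)CC[C@H](O[Si](C)(C)C(C)(C)C)[C@@](C)(C(=O)OCC[Si](C)(C)C)[C@H]3[C@@H]2C(=O)OCC[Si](C)(C)C
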